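## Retrosynthetic overview

1. The tetronic acid ring is closed last, by Dieckmann condensation of the α‑propanoyloxy methyl ester 26; the furan ring is bought as 3‑bromofuran and attached in step 3.
2. The (E,E)‑diene is cut at its central σ‑bond: Suzuki–Miyaura coupling of vinyl iodide 12 (fragment A) with alkenylboronate 25 (fragment B).
3. Fragment A comes from (R)‑citronellal: methylenation, selective ozonolysis, B‑alkyl Suzuki coupling with 3‑bromofuran, acetylide alkylation, Negishi carboalumination–iodination.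
4. Fragment B comes from (R)‑β‑citronellene: selective ozonolysis to the acid, Evans enolate hydroxylation (sets the carbinol centre), propanoylation, cross‑metathesis with vinyl‑Bpin.
5. Ring order: furan (preformed, present from step 3), then tetronic acid (step 14).

Assumption: (R)‑citronellal and (R)‑β‑citronellene are bought, or upgraded, to at least 97% ee.

## Route

Step 1
Reactants: 1 (R)‑citronellal [(3R)‑3,7‑dimethyloct‑6‑enal]
Product: 2 (4R)‑4,8‑dimethylnona‑1,7‑diene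
Conditions: Ph3PCH3Br, KOtBu, THF, 0 °C → rt
Reagents that add atoms: methyltriphenylphosphonium bromide, C[P+](c1ccccc1)(c1ccccc1)c1ccccc1.[Br-]
Why: Wittig methylenation of the aldehyde with the non‑stabilised ylide adds the extra chain carbon and leaves the β‑stereocentre (future C10 of the side chain) untouched.

Step 2
Reactants: 2 (4R)‑4,8‑dimethylnona‑1,7‑diene
Product: 5 (4R)‑4‑methylhept‑6‑en‑1‑ol, via ozonide 3 (not isolated), via (4R)‑4‑methylhept‑6‑enal 4 (not isolated)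
Conditions: O3, CH2Cl2, −78 °C (Sudan Red 7B end point); then NaBH4, MeOH, −78 °C → rt
Reagents that add atoms: ozone, [O-][O+]=O
Why: Chemoselective ozonolysis, since ozone attacks the electron‑rich trisubstituted alkene much faster than the monosubstituted one, and borohydride reduces the ozonide straight to the primary alcohol.

Step 3
Reactants: 5 (4R)‑4‑methylhept‑6‑en‑1‑ol; 6 3‑bromofuran
Product: 8 (4S)‑7‑(furan‑3‑yl)‑4‑methylheptan‑1‑ol, via bis‑9‑BBN adduct 7 (not isolated)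
Conditions: 9‑BBN (2.2 equiv), THF, 0 °C → rt; then 6, PdCl2(dppf) (5 mol%), aq. K3PO4, DMF, 50 °C
Reagents that add atoms: none
Why: Anti‑Markovnikov hydroboration of the terminal alkene (the O–H is only borylated) followed by B‑alkyl Suzuki–Miyaura coupling forms the sp3–sp2 bond to the furan, and the alcohol returns on aqueous work‑up.

Step 4
Reactants: 8 (4S)‑7‑(furan‑3‑yl)‑4‑methylheptan‑1‑ol
Product: 9 3‑[(4S)‑7‑iodo‑4‑methylheptyl]furan
Conditions: I2, PPh3, imidazole, CH2Cl2, 0 °C → rt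
Reagents that add atoms: iodine, [I][I]
Why: Appel‑type iodination converts the primary alcohol into the iodide under buffered conditions that the furan tolerates.

Step 5
Reactants: 9 3‑[(4S)‑7‑iodo‑4‑methylheptyl]furan
Product: 10 3‑[(4R)‑4‑methylnon‑8‑yn‑1‑yl]furan
Conditions: LiC≡CH·H2NCH2CH2NH2 (3 equiv), DMSO, 15 °C → rt
Reagents that add atoms: lithium acetylide–ethylenediamine complex, [Li+].[C-]#C.NCCN
Why: SN2 alkylation of lithium acetylide by the unhindered primary iodide gives the terminal alkyne with the three‑methylene spacer.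

Step 6
Reactants: 10 3‑[(4R)‑4‑methylnon‑8‑yn‑1‑yl]furan
Product: 12 3‑[(4S,8E)‑9‑iodo‑4,8‑dimethylnon‑8‑en‑1‑yl]furan, via alkenylalane 11 (not isolated)
Conditions: Me3Al (2.5 equiv), Cp2ZrCl2 (0.25 equiv), CH2Cl2, 0 °C → rt; then I2, THF, −30 → 0 °C
Reagents that add atoms: trimethylaluminium, C[Al](C)C; iodine, [I][I]
Why: Negishi zirconium‑catalysed carboalumination adds methyl and aluminium syn with aluminium at the terminus, and iodinolysis with retention gives the (E)‑trisubstituted vinyl iodide.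

Step 7
Reactants: 13 (R)‑β‑citronellene [(3R)‑3,7‑dimethylocta‑1,6‑diene]
Product: 16 (4R)‑4‑methylhex‑5‑enoic acid, via ozonide 14 (not isolated), via (4R)‑4‑methylhex‑5‑enal 15 (not isolated)
Conditions: O3, CH2Cl2, −78 °C (Sudan Red 7B end point); then acetone, CrO3/H2SO4/H2O (Jones oxidation), 0 °C
Reagents that add atoms: ozone, [O-][O+]=O; water (from the aqueous CrO3/H2SO4), O
Why: Chemoselective ozonolysis of the trisubstituted alkene with oxidative Jones work‑up gives the acid in one flask, and the non‑enolisable allylic stereocentre is kept.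

Step 8
Reactants: 16 (4R)‑4‑methylhex‑5‑enoic acid; 17 (4R)‑4‑benzyl‑1,3‑oxazolidin‑2‑one
Product: 19 (4R)‑4‑benzyl‑3‑[(4R)‑4‑methylhex‑5‑enoyl]‑1,3‑oxazolidin‑2‑one, via pivaloyl mixed anhydride 18 (not isolated)
Conditions: t‑BuCOCl, Et3N, THF, −20 °C; then LiCl, 17, −20 °C → rt
Reagents that add atoms: none
Why: N‑acylation of the Evans auxiliary through the mixed anhydride, in which the less hindered acyl group is transferred.

Step 9
Reactants: 19 (4R)‑4‑benzyl‑3‑[(4R)‑4‑methylhex‑5‑enoyl]‑1,3‑oxazolidin‑2‑one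
Product: 22 (4R)‑4‑benzyl‑3‑[(2R,4R)‑2‑hydroxy‑4‑methylhex‑5‑enoyl]‑1,3‑oxazolidin‑2‑one, via sodium enolate 20 (not isolated), via sodium alkoxide 21 (not isolated)
Conditions: NaN(SiMe3)2, THF, −78 °C; 3‑phenyl‑2‑(phenylsulfonyl)oxaziridine, −78 °C; camphorsulfonic acid quench
Reagents that add atoms: 3‑phenyl‑2‑(phenylsulfonyl)oxaziridine (Davis reagent), O=S(=O)(c1ccccc1)N1OC1c1ccccc1
Why: Evans asymmetric enolate hydroxylation, in which the chelated sodium (Z)‑enolate is oxidised on the face opposite the benzyl group, so the (R)‑auxiliary sets the new carbinol centre as R (dr expected ≥95:5, minor isomer removed by chromatography).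

Step 10
Reactants: 22 (4R)‑4‑benzyl‑3‑[(2R,4R)‑2‑hydroxy‑4‑methylhex‑5‑enoyl]‑1,3‑oxazolidin‑2‑one
Product: 23 methyl (2R,4R)‑2‑hydroxy‑4‑methylhex‑5‑enoate
Conditions: MeMgBr (1.2 equiv) in MeOH (gives MeOMgBr), 0 °C; 1 M HCl quench
Reagents that add atoms: methanol, CO
Why: Transesterification by the magnesium methoxide attacks the exocyclic imide carbonyl and releases the auxiliary without epimerising the α‑hydroxy centre.

Step 11
Reactants: 23 methyl (2R,4R)‑2‑hydroxy‑4‑methylhex‑5‑enoate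
Product: 24 methyl (2R,4R)‑4‑methyl‑2‑(propanoyloxy)hex‑5‑enoate
Conditions: EtCOCl, pyridine, DMAP (cat.), CH2Cl2, 0 °C → rt
Reagents that add atoms: propanoyl chloride, CCC(=O)Cl
Why: DMAP‑catalysed O‑acylation installs the propanoate that later supplies C2, C3 and the 3‑methyl group of the tetronic acid.

Step 12
Reactants: 24 methyl (2R,4R)‑4‑methyl‑2‑(propanoyloxy)hex‑5‑enoate
Product: 25 methyl (2R,4R,5E)‑4‑methyl‑2‑(propanoyloxy)‑6‑(4,4,5,5‑tetramethyl‑1,3,2‑dioxaborolan‑2‑yl)hex‑5‑enoate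
Conditions: vinyl‑Bpin (4 equiv), second‑generation Hoveyda–Grubbs catalyst (5 mol%), CH2Cl2, 40 °C
Reagents that add atoms: 2‑ethenyl‑4,4,5,5‑tetramethyl‑1,3,2‑dioxaborolane, C=CB1OC(C)(C)C(C)(C)O1
Why: Olefin cross‑metathesis driven by loss of ethene, where the allylic branch and the bulky boronate favour the (E)‑alkenylboronate.

Step 13
Reactants: 12 3‑[(4S,8E)‑9‑iodo‑4,8‑dimethylnon‑8‑en‑1‑yl]furan; 25 methyl (2R,4R,5E)‑4‑methyl‑2‑(propanoyloxy)‑6‑(4,4,5,5‑tetramethyl‑1,3,2‑dioxaborolan‑2‑yl)hex‑5‑enoate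
Product: 26 methyl (2R,4R,5E,7E,12R)‑15‑(furan‑3‑yl)‑4,8,12‑trimethyl‑2‑(propanoyloxy)pentadeca‑5,7‑dienoate
Conditions: Pd(PPh3)4 (5 mol%), TlOEt (1.8 equiv), THF/H2O (3:1), rt
Reagents that add atoms: none
Why: Suzuki–Miyaura sp2–sp2 coupling proceeds with retention at both alkenes to give the (5E,7E)‑diene, and the thallium base makes transmetalation fast at room temperature so both esters survive.

Step 14
Reactants: 26 methyl (2R,4R,5E,7E,12R)‑15‑(furan‑3‑yl)‑4,8,12‑trimethyl‑2‑(propanoyloxy)pentadeca‑5,7‑dienoate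
Product: 29 (5R)‑5‑[(2R,3E,5E,10R)‑13‑(furan‑3‑yl)‑2,6,10‑trimethyltrideca‑3,5‑dien‑1‑yl]‑4‑hydroxy‑3‑methylfuran‑2(5H)‑one, via lithium ester enolate 27 (not isolated), via lithium tetronate 28 (not isolated)
Conditions: LiN(SiMe3)2 (3 equiv), THF, −78 → 0 °C; then 1 M HCl
Reagents that add atoms: none
Why: Dieckmann (intramolecular Claisen) condensation of the propanoate enolate onto the methyl ester closes the tetronic acid, which is deprotonated at once to the tetronate, shielding C5 from epimerisation until acid work‑up.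

## Compound list

1 | (R)‑citronellal, (3R)‑3,7‑dimethyloct‑6‑enal | O=CC[C@H](C)CCC=C(C)C | starting material
2 | (4R)‑4,8‑dimethylnona‑1,7‑diene | C=CC[C@H](C)CCC=C(C)C | intermediate
3 | 3,3‑dimethyl‑5‑[(3R)‑3‑methylhex‑5‑en‑1‑yl]‑1,2,4‑trioxolane (ozonide of 2) | C=CC[C@H](C)CCC1OOC(C)(C)O1 | intermediate
4 | (4R)‑4‑methylhept‑6‑enal | C=CC[C@H](C)CCC=O | intermediate
5 | (4R)‑4‑methylhept‑6‑en‑1‑ol | C=CC[C@H](C)CCCO | intermediate
6 | 3‑bromofuran | Brc1ccoc1 | starting material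
7 | 9‑{[(4S)‑7‑(9‑borabicyclo[3.3.1]nonan‑9‑yl)‑4‑methylheptyl]oxy}‑9‑borabicyclo[3.3.1]nonane | B1(CCC[C@H](C)CCCOB2C3CCCC2CCC3)C2CCCC1CCC2 | intermediate
8 | (4S)‑7‑(furan‑3‑yl)‑4‑methylheptan‑1‑ol | OCCC[C@@H](C)CCCc1ccoc1 | intermediate
9 | 3‑[(4S)‑7‑iodo‑4‑methylheptyl]furan | ICCC[C@@H](C)CCCc1ccoc1 | intermediate
10 | 3‑[(4R)‑4‑methylnon‑8‑yn‑1‑yl]furan | C#CCCC[C@@H](C)CCCc1ccoc1 | intermediate
11 | [(1E,6S)‑9‑(furan‑3‑yl)‑2,6‑dimethylnon‑1‑en‑1‑yl]dimethylalumane | C[Al](C)/C=C(\C)CCC[C@@H](C)CCCc1ccoc1 | intermediate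
12 | 3‑[(4S,8E)‑9‑iodo‑4,8‑dimethylnon‑8‑en‑1‑yl]furan | I/C=C(\C)CCC[C@@H](C)CCCc1ccoc1 | intermediate
13 | (R)‑β‑citronellene, (3R)‑3,7‑dimethylocta‑1,6‑diene | C=C[C@H](C)CCC=C(C)C | starting material
14 | 3,3‑dimethyl‑5‑[(3R)‑3‑methylpent‑4‑en‑1‑yl]‑1,2,4‑trioxolane (ozonide of 13) | C=C[C@H](C)CCC1OOC(C)(C)O1 | intermediate
15 | (4R)‑4‑methylhex‑5‑enal | C=C[C@H](C)CCC=O | intermediate
16 | (4R)‑4‑methylhex‑5‑enoic acid | C=C[C@H](C)CCC(=O)O | intermediate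
17 | (4R)‑4‑benzyl‑1,3‑oxazolidin‑2‑one | O=C1N[C@H](Cc2ccccc2)CO1 | starting material
18 | (4R)‑4‑methylhex‑5‑enoic 2,2‑dimethylpropanoic anhydride | C=C[C@H](C)CCC(=O)OC(=O)C(C)(C)C | intermediate
19 | (4R)‑4‑benzyl‑3‑[(4R)‑4‑methylhex‑5‑enoyl]‑1,3‑oxazolidin‑2‑one | C=C[C@H](C)CCC(=O)N1[C@H](Cc2ccccc2)COC1=O | intermediate
20 | sodium (1Z,4R)‑1‑[(4R)‑4‑benzyl‑2‑oxo‑1,3‑oxazolidin‑3‑yl]‑4‑methylhexa‑1,5‑dien‑1‑olate | [Na+].C=C[C@H](C)C/C=C(\[O-])N1[C@H](Cc2ccccc2)COC1=O | intermediate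
21 | sodium (2R,4R)‑1‑[(4R)‑4‑benzyl‑2‑oxo‑1,3‑oxazolidin‑3‑yl]‑4‑methyl‑1‑oxohex‑5‑en‑2‑olate | [Na+].C=C[C@H](C)C[C@@H]([O-])C(=O)N1[C@H](Cc2ccccc2)COC1=O | intermediate
22 | (4R)‑4‑benzyl‑3‑[(2R,4R)‑2‑hydroxy‑4‑methylhex‑5‑enoyl]‑1,3‑oxazolidin‑2‑one | C=C[C@H](C)C[C@@H](O)C(=O)N1[C@H](Cc2ccccc2)COC1=O | intermediate
23 | methyl (2R,4R)‑2‑hydroxy‑4‑methylhex‑5‑enoate | C=C[C@H](C)C[C@@H](O)C(=O)OC | intermediate
24 | methyl (2R,4R)‑4‑methyl‑2‑(propanoyloxy)hex‑5‑enoate | C=C[C@H](C)C[C@@H](OC(=O)CC)C(=O)OC | intermediate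
25 | methyl (2R,4R,5E)‑4‑methyl‑2‑(propanoyloxy)‑6‑(4,4,5,5‑tetramethyl‑1,3,2‑dioxaborolan‑2‑yl)hex‑5‑enoate | CC1(C)OB(/C=C/[C@H](C)C[C@@H](OC(=O)CC)C(=O)OC)OC1(C)C | intermediate
26 | methyl (2R,4R,5E,7E,12R)‑15‑(furan‑3‑yl)‑4,8,12‑trimethyl‑2‑(propanoyloxy)pentadeca‑5,7‑dienoate | COC(=O)[C@@H](C[C@@H](C)/C=C/C=C(\C)CCC[C@@H](C)CCCc1ccoc1)OC(=O)CC | intermediate
27 | lithium 1‑{[(2R,4R,5E,7E,12R)‑15‑(furan‑3‑yl)‑1‑methoxy‑4,8,12‑trimethyl‑1‑oxopentadeca‑5,7‑dien‑2‑yl]oxy}prop‑1‑en‑1‑olate | [Li+].COC(=O)[C@@H](C[C@@H](C)/C=C/C=C(\C)CCC[C@@H](C)CCCc1ccoc1)OC([O-])=CC | intermediate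
28 | lithium tetronate of 29, lithium (5R)‑5‑[(2R,3E,5E,10R)‑13‑(furan‑3‑yl)‑2,6,10‑trimethyltrideca‑3,5‑dien‑1‑yl]‑3‑methyl‑2‑oxo‑2,5‑dihydrofuran‑4‑olate | [Li+].CC1=C([O-])[C@@H](C[C@@H](C)/C=C/C=C(\C)CCC[C@@H](C)CCCc2ccoc2)OC1=O | intermediate
29 | (5R)‑5‑[(2R,3E,5E,10R)‑13‑(furan‑3‑yl)‑2,6,10‑trimethyltrideca‑3,5‑dien‑1‑yl]‑4‑hydroxy‑3‑methylfuran‑2(5H)‑one (CNP0246504.1) | CC1=C(O)[C@@H](C[C@@H](C)/C=C/C=C(\C)CCC[C@@H](C)CCCc2ccoc2)OC1=O | target

## Step count and risks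

Total step count: 14. Longest linear sequence: 8 steps (steps 1–6, 13, 14, or equally steps 7–14).

The three steps most likely to fail:

Step 12 (cross‑metathesis). The alkene carries an allylic branch, so conversion may stall while vinyl‑Bpin homodimerises. The fallback sets out from 24: ozonolysis of the vinyl group (O3, CH2Cl2, −78 °C; PPh3) gives methyl (2R,4R)‑4‑methyl‑5‑oxo‑2‑(propanoyloxy)pentanoate F1, which is used crude to protect its α‑stereocentre. Takai–Utimoto borylolefination (CrCl2, Cl2CHBpin, LiI, THF, rt) then builds the (E)‑alkenylboronate from the aldehyde, and the fallback comes back to the route at 25.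

Step 13 (Suzuki coupling). Aqueous base may cleave the activated α‑propanoyloxy ester or protodeboronate 25. The fallback sets out from 23, before the acyl group is present: cross‑metathesis with vinyl‑Bpin gives methyl (2R,4R,5E)‑2‑hydroxy‑4‑methyl‑6‑(4,4,5,5‑tetramethyl‑1,3,2‑dioxaborolan‑2‑yl)hex‑5‑enoate F2. Suzuki coupling of this with 12 gives methyl (2R,4R,5E,7E,12R)‑15‑(furan‑3‑yl)‑2‑hydroxy‑4,8,12‑trimethylpentadeca‑5,7‑dienoate F3, and propanoylation (EtCOCl, pyridine, DMAP) comes back to the route at 26.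

Step 14 (Dieckmann closure). C5 may epimerise, or closure may be incomplete, on the most valuable intermediate. The fallback sets out from 24 and closes the ring first (LiN(SiMe3)2, THF, −78 → 0 °C) to (5R)‑4‑hydroxy‑3‑methyl‑5‑[(2R)‑2‑methylbut‑3‑en‑1‑yl]furan‑2(5H)‑one F4, where a C5 epimer can be removed on cheap material. Cross‑metathesis with vinyl‑Bpin gives (5R)‑4‑hydroxy‑3‑methyl‑5‑[(2R,3E)‑2‑methyl‑4‑(4,4,5,5‑tetramethyl‑1,3,2‑dioxaborolan‑2‑yl)but‑3‑en‑1‑yl]furan‑2(5H)‑one F5. Suzuki coupling of its base‑stable tetronate salt with 12 (Pd(PPh3)4, TlOEt 3 equiv, THF/H2O) arrives directly at 29.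

## Further compounds

F1 | step 12 | methyl (2R,4R)‑4‑methyl‑5‑oxo‑2‑(propanoyloxy)pentanoate | O=C[C@H](C)C[C@@H](OC(=O)CC)C(=O)OC
F2 | step 13 | methyl (2R,4R,5E)‑2‑hydroxy‑4‑methyl‑6‑(4,4,5,5‑tetramethyl‑1,3,2‑dioxaborolan‑2‑yl)hex‑5‑enoate | CC1(C)OB(/C=C/[C@H](C)C[C@@H](O)C(=O)OC)OC1(C)C
F3 | step 13 | methyl (2R,4R,5E,7E,12R)‑15‑(furan‑3‑yl)‑2‑hydroxy‑4,8,12‑trimethylpentadeca‑5,7‑dienoate | COC(=O)[C@H](O)C[C@@H](C)/C=C/C=C(\C)CCC[C@@H](C)CCCc1ccoc1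
F4 | step 14 | (5R)‑4‑hydroxy‑3‑methyl‑5‑[(2R)‑2‑methylbut‑3‑en‑1‑yl]furan‑2(5H)‑one | CC1=C(O)[C@@H](C[C@@H](C)C=C)OC1=O
F5 | step 14 | (5R)‑4‑hydroxy‑3‑methyl‑5‑[(2R,3E)‑2‑methyl‑4‑(4,4,5,5‑tetramethyl‑1,3,2‑dioxaborolan‑2‑yl)but‑3‑en‑1‑yl]furan‑2(5H)‑one | CC1=C(O)[C@@H](C[C@@H](C)/C=C/B2OC(C)(C)C(C)(C)O2)OC1=O
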